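Readings and results stem from a simulated flask with constants of no real substance, and the scatter is random.

Thursday's run at 46 °C had flattened in Q from 60.0 min on, and Wednesday's flask at 40 °C, followed to 90.0 min, did the same, so I asked which number had to be known well for Wednesday's flask.

| setting | Wednesday's | Thursday's | flask |
|---|---|---|---|
| X | 0.12 M | 0.12 M | 0.12 M |
| L | 1 equiv | 1 equiv | 1.00 equiv |
| temperature | 40 °C | 46 °C | 40 °C |
| remark | the very flask that is asked about, followed so far | run made earlier |  |
| time |  |  | 2.0 h |

| run | time / min | Q / % | X / % |
|---|---|---|---|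
| Wednesday's | 15.0 | 12.5 | 64.5 |
| Wednesday's | 30.0 | 18.4 | 45.5 |
| Wednesday's | 40.0 | 19.7 | 38.6 |
| Wednesday's | 60.0 | 21.4 | 33.2 |
| Wednesday's | 80.0 | 20.8 | 31.0 |
| Wednesday's | 90.0 | 21.8 | 30.6 |
| Thursday's | 15.0 | 14.7 | 64.3 |
| Thursday's | 30.0 | 19.0 | 44.7 |
| Thursday's | 40.0 | 19.8 | 38.8 |
| Thursday's | 60.0 | 20.3 | 34.2 |
| Thursday's | 80.0 | 19.7 | 32.6 |
| Thursday's | 90.0 | 20.1 | 32.1 |

(standard deviation of a reading: 0.5 percentage points)

- as a solid, counted per litre of solution: X
- Q taken out counts as made
- steps under discussion: X <-> Z; 2 L -> D; Z + L -> Q
- at the start none of X is in solution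
- additions bring no volume worth counting

- north: at 2.0 h raise the temperature by 15 K, then wait 2.0 h
- west: at 2.0 h add L, 100 % of the amount charged, then wait 2.0 h
- south-east: change nothing and wait 2.0 h more
- north-east: at 2.0 h take out 90 % of the Q then present, then wait 2.0 h

1. Q, in percent of the X first charged, at 2.0 h
2. which option adds most Q ("none" when 2 percentage points or less is all one gets) (north / west / south-east / north-east / none)
3. Q present, with what was taken out counted in, in percent of the X first charged, after west
4. Q present, with what was taken out counted in, in percent of the X first charged, after north-east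

1. The plateau of Q had to be known well, since any error in it passed point for point into the answer. The mean of Wednesday's 3 last readings was 21.3 %, with a standard deviation of 0.29 percentage points.

2. The time scale mattered little. From Wednesday's reading at 15.0 min I got 11.8 min for the gap half-life, the time in which the distance of Q from its plateau halves. So 2.0 h was 10.2 gap half-lives, leaving 0.018 points to come. Had it been twice as long, 0.63 points would have remained, still less than 2 points.

3. Temperature was not in question for this flask, though Thursday's plateau of 20.0 % lay 1.3 points lower.

4. So I committed to 21.3 % at 2.0 h. Z by difference stood at 47.6 % in Wednesday's reading at 90.0 min, more than Q, so I read L as the limiting reagent and expected a gain from west and 21.3 % after north-east. Z by difference in Wednesday's reading at 15.0 min was 23.0 %, so by my reckoning fresh L would meet twice that [Z]. Taking that early [Z] as what the first charge of L met, and supposing that the share of L caught goes with [Z], my estimate for west was 65.5 %.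

The forecast gave 21.8 %, west, 47 % for west and 22 % for north-east, on the ground that “Z is plentiful, so the stall must come from L having run out”, and its west figure lay below mine.

Wednesday's flask gave 21.4 % at 2.0 h, 63.3 % after west, and 21.4 % after north-east.

    X ⇌ Z, rate k1*(cs1 - [Z]) while solid is left; crystals form when [Z] > cs1 (solubility = 0.0580 M, k = 0.00114 s⁻¹)
    2 L → D (k = 0.0234 L mol⁻¹ s⁻¹, Ea = 49.0 kJ mol⁻¹)
    Z + L → Q (k = 0.0361 L mol⁻¹ s⁻¹, Ea = 67.0 kJ mol⁻¹)
    (constants at 40 °C)

At 2.00 h, 10.2 gap half-lives in, free L in Wednesday's flask stood at 0 % of its charge. Thursday's own readings give a gap half-life of 7.86 min, so its last reading at 90.0 min lay 11.5 gap half-lives in, with 0.0071 points to come. Thursday's flask stood at 19.7 % there and at 19.7 % at 2.0 h.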